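The easy mistake with this flask is to read its speed from the charged concentrations, when the speed also follows a chain carrier that no charge contains.

    initiator → 2 initiating radical (k1 = 0.0095 h⁻¹)
    substrate + initiating radical → capped initiator + first chain carrier (k2 = 1.9 × 10⁷ M⁻¹ h⁻¹)
    coupling partner + first chain carrier ⇌ product + second chain carrier (K3 = 0.46, k3 = 5.6 × 10⁵ M⁻¹ h⁻¹)
    substrate + second chain carrier → by-product + first chain carrier (k4 = 6.1 × 10⁵ M⁻¹ h⁻¹)
    2 first chain carrier → ended chains A (k5 = 7.5 × 10⁷ M⁻¹ s⁻¹)
    2 second chain carrier → ended chains B (k6 = 1.9 × 10⁸ M⁻¹ s⁻¹)

substrate 0.50 M; coupling partner 0.475 M (fed, over 25 h); initiator 44 mM; time 6.0 d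

- which holds at 6.0 d: what has brought the reaction to rest, or that it has not come to rest (it is still moving / all of the substrate has reacted / forward and back rates have come level / the coupling partner has run out first)
- share of the substrate used up at 6.0 d
- product at 6.0 d, in percent of the substrate charged

- a species is counted by the substrate in it: one ended chains A counts as two
- for a step with 2 of a species take k times the square, and two of it per event
- the reaction counts as stopped when no species that holds the substrate changes by six tenths of a point or more over the second half of the time
- run time (flask): 6.0 d

I keep the ledger in coupling partner, the limiting reagent by charge. First entry: each one taken becomes one product, so the books hold 95.0% product at most, in percent of the substrate charged. Second entry: by the asked time the initiator has given 0.0656 M of initiating radical, and each starts one chain. Third entry: the speed at which partner leaves, which I take as the speed of second chain carrier on substrate, so I reckon the rate as first order in c(substrate) and in c(second chain carrier). That carrier concentration needs two balances, the cycle's and the one between making and ending: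

c(first chain carrier)/c(second chain carrier) = (6.1 × 10⁵ M⁻¹ h⁻¹ c(substrate) + 1.22 × 10⁶ M⁻¹ h⁻¹ c(product)) / (5.6 × 10⁵ M⁻¹ h⁻¹ c(coupling partner))

c(second chain carrier) = sqrt( 0.0095 h⁻¹ c(initiator) / (1.9 × 10⁸ M⁻¹ s⁻¹ + 7.5 × 10⁷ M⁻¹ s⁻¹ × ratio²) )

I open the books at mid-ledger: 0.237 M each of partner and product, which is half of the partner charge, 0.263 M substrate, and initiator at its half-life of 3.0 d. The ratio is 3.38, which gives

c(second chain carrier) = 7.45 nM

This is the carrier level, where carriers end as fast as initiator makes them. The rate there is 0.00119 M h⁻¹. The remaining partner then needs 8.30 d, longer than the whole run, so I commit to a reaction still moving. That rate held over the run gives 34.4% product, less than the ceiling of 95.0%, and I commit to that figure as a rough one. Of the carriers that end, 81.8% go to ended chains A, which hold substrate and no product, so I put conversion above yield by about 10.7% of the substrate charged.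

The forecast says it is still moving, with 65% conversion and 52% product, holding that “The reverse of the transfer step slows the reaction”. Its product figure stands higher than my 34.4%.

The flask gives it is still moving, with 63.0% conversion and 53.4% product. It takes a charge of coupling partner of 0.402 M or 0.563 M to move that yield by 5 points. Against my mid-ledger 7.45 nM, the flask reads 8.93 nM at 3.00 d. With the flask's amounts at 6.00 d the ratio is 3.76, and the two lines give 4.86 nM against 4.80 nM read. The neighbour read at 4.0 d has ratio 3.06, which gives 7.23 nM against 7.10 nM read.

(The numbers are invented; no experiment stands behind them.)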